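The ten-membered carbocycle (C1–C10, germacrane numbering) is never closed head-to-tail. Its γ,δ-unsaturated ketone array C1(=O)–C2–C3–C4(CH3)=C5 is a Claisen retron. The ring is therefore traced back to an eight-membered 2-methyleneoxocane (O, C1, C10, C9, C8, C7, C6, C5) that carries an isopropenyl group on C5 and comes from an eight-membered lactone. One thermal [3,3] shift forms C2–C3, turns the ring oxygen into the C1 ketone and takes C2–C4 into the ring (net two atoms more). It also delivers the (Z)-C4=C5 alkene needed for the cis-epoxide. A C7 exocyclic methylene masks the ketone on which the butenolide is later built.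

Key step: step 12

Remark (numbering): C1 = ring ketone, C4/C5 = epoxide, C6 = lactone carbinol, C7=C11 = butenolide alkene, C8 = methacrylate carbinol, C10 = CH(CH3), C12 = lactone C=O, C13 = CH2OAc.
Remark (reading of the SMILES): it encodes a cis (Z-derived) 4,5-epoxide with the epoxide O, O6, O8 and the C10 methyl on one ring face (4S,5R,6R,8R,10S), and this is taken at face value.

Step 1
Reactants: 1 2-methylidenepropane-1,3-diol
Product: 2 2-[(methoxymethoxy)methyl]prop-2-en-1-ol
Conditions: NaH (1 equiv), THF, 0 °C; MOMCl (1 equiv)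
Reagents that add atoms: chloromethyl methyl ether (MOMCl), COCCl
Why: O-alkylation of the sparingly soluble mono-sodium alkoxide (Williamson-type acetal formation) favours single protection; no stereocentre is involved.

Step 2
Reactants: 2 2-[(methoxymethoxy)methyl]prop-2-en-1-ol
Product: 3 2-[(methoxymethoxy)methyl]prop-2-enal
Conditions: activated MnO2, CH2Cl2, rt; used at once
Reagents that add atoms: none
Why: MnO2 oxidation of an allylic alcohol stops at the enal and leaves the MOM acetal untouched.

Step 3
Reactants: 4 (R)-3-bromo-2-methylpropan-1-ol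
Product: 5 (R)-(3-bromo-2-methylpropoxy)(tert-butyl)dimethylsilane
Conditions: TBSCl, imidazole, CH2Cl2, 0 °C to rt
Reagents that add atoms: tert-butyldimethylsilyl chloride, CC(C)(C)[Si](C)(C)Cl
Why: Standard silyl ether formation; the chiral-pool centre (future C10) is not touched.

Step 4
Reactants: 5 (R)-(3-bromo-2-methylpropoxy)(tert-butyl)dimethylsilane
Product: 6 (R)-tert-butyl(3-iodo-2-methylpropoxy)dimethylsilane
Conditions: NaI, acetone, reflux
Reagents that add atoms: sodium iodide, [Na+].[I-]
Why: Finkelstein exchange (SN2 at the primary carbon C9) is driven by precipitation of the bromide salt and does not involve the adjacent stereocentre.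

Step 5
Reactants: 6 (R)-tert-butyl(3-iodo-2-methylpropoxy)dimethylsilane; 3 2-[(methoxymethoxy)methyl]prop-2-enal
Product: 8 (3R,5S)-6-(tert-butyldimethylsilyloxy)-2-[(methoxymethoxy)methyl]-5-methylhex-1-en-3-ol (8R,10S), via dialkylzinc 7 (not isolated)
Conditions: Et2Zn (neat), CuI (cat.), 50 °C, then vacuum; (1S,2S)-1,2-bis(trifluoromethanesulfonamido)cyclohexane (cat.), Ti(OiPr)4, toluene, −20 °C, then 3; aq HCl work-up
Reagents that add atoms: none
Why: Iodine–zinc exchange gives a dialkylzinc whose stereocentre is β to zinc and therefore secure, and the titanium/bis-sulfonamide-catalysed asymmetric 1,2-addition to the enal forms C8–C9, the (1S,2S)-ligand directing alkyl transfer to the Re face to set 8R.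

Step 6
Reactants: 8 (8R,10S)-allylic alcohol
Product: 9 (8R,10S)-bis-TBS ether of 8, the 2-substituted allyl MOM ether CH2=C7(R)–C6H2–OMOM
Conditions: TBSCl, imidazole, DMAP (cat.), DMF, 40 °C
Reagents that add atoms: tert-butyldimethylsilyl chloride, CC(C)(C)[Si](C)(C)Cl
Why: Silylation blocks O8 for the organolithium, lactonisation and titanium steps and keeps O8 distinct from O6 (MOM).

Step 7
Reactants: 9 allyl MOM ether; 10 methacrolein
Product: 12 (3R,4R,6R,8S)-6,9-bis(tert-butyldimethylsilyloxy)-4-(methoxymethoxy)-2,8-dimethyl-5-methylidenenon-1-en-3-ol (5R,6R,8R,10S), via allylborane 11 (not isolated)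
Conditions: s-BuLi, THF, −78 °C; (−)-Ipc2BOMe; BF3·OEt2; 10, −78 °C; NaOH, H2O2, 0 °C
Reagents that add atoms: none
Why: Asymmetric γ-alkoxyallylboration: chelation-controlled lithiation at C6 and boron capture at C11 give the allylborane with OMOM cis to CH2B, and its closed chair transition state forms C5–C6 with a syn O5/O6 relationship and regenerates C7=CH2, while the isopinocampheyl groups select the Si face of the aldehyde (5R, hence 6R).

Step 8
Reactants: 12 bis-TBS homoallylic alcohol
Product: 13 (2S,4R,6R,7R)-4-(tert-butyldimethylsilyloxy)-6-(methoxymethoxy)-2,8-dimethyl-5-methylidenenon-8-ene-1,7-diol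
Conditions: HF·pyridine, pyridine, THF, 0 °C
Reagents that add atoms: none
Why: In buffered fluoride desilylation the unhindered primary C1 silyl ether is cleaved faster than the hindered secondary allylic C8 silyl ether.

Step 9
Reactants: 13 1,7-diol
Product: 14 (2S,4R,6R,7R)-4-(tert-butyldimethylsilyloxy)-7-hydroxy-6-(methoxymethoxy)-2,8-dimethyl-5-methylidenenon-8-enoic acid
Conditions: TEMPO (cat.), PhI(OAc)2, MeCN/pH 7 buffer, rt
Reagents that add atoms: water, O
Why: Oxoammonium (TEMPO/BAIB) oxidation takes the primary alcohol through the aldehyde hydrate to the acid and is selective over the hindered secondary C5 carbinol; the neutral medium keeps C10 intact.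

Step 10
Reactants: 14 seco acid
Product: 15 (3S,5R,7R,8R)-5-(tert-butyldimethylsilyloxy)-7-(methoxymethoxy)-3-methyl-6-methylidene-8-(prop-1-en-2-yl)oxocan-2-one (ring O, C1, C10, C9, C8, C7, C6, C5)
Conditions: MNBA, DMAP, CH2Cl2 (high dilution, slow addition), rt
Reagents that add atoms: none
Why: Shiina lactonisation, an acyl-transfer method proven for eight-membered lactones, closes O5–C1 with retention at C5; the sp2 C7 and four ring substituents reduce the entropic and transannular cost.

Step 11
Reactants: 15 eight-membered lactone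
Product: 16 (2R,3R,5R,7S)-5-(tert-butyldimethylsilyloxy)-3-(methoxymethoxy)-7-methyl-4,8-dimethylidene-2-(prop-1-en-2-yl)oxocane
Conditions: Cp2TiMe2, toluene, 75 °C, dark; filtration through basic alumina
Reagents that add atoms: dimethyltitanocene, C[Ti+2]C.c1cc[cH-]c1.c1cc[cH-]c1
Why: Petasis methylenation: thermally generated titanocene methylidene converts the only carbonyl of 15 into the exocyclic enol ether C1=C2H2 by [2+2] addition and cycloreversion; it is non-basic (C10 safe), and isolating 16 removes titanium before a ketone appears.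

Step 12
Reactants: 16 2-methyleneoxocane
Product: 17 (2S,4R,6S,7Z)-4-(tert-butyldimethylsilyloxy)-6-(methoxymethoxy)-2,8-dimethyl-5-methylidenecyclodec-7-en-1-one (germacrane numbering 4Z,6S,8R,10S)
Conditions: o-xylene, 140 °C, sealed base-washed tube
Reagents that add atoms: none
Why: Heating brings the exocyclic C1=C2 enol ether and the C5 isopropenyl group of 16 into a chair-like six-centre array (C2=C1–O–C5–C4=C3), in which C2–C3 forms as O–C5 breaks in a concerted suprafacial [3,3]-sigmatropic (Claisen) shift driven by formation of the C1=O bond. The closest known reaction type is the Claisen ring expansion of 2-methylene-ω-vinyl cyclic ethers made by lactone methylenation, which turns an n-membered oxacycle into an (n+2)-membered cycloalkenone. The only ring closed is the ten-membered carbocycle, closed at C2–C3 through a bicyclo[5.3.1]-type transition state in which the five-atom tether C6–C10 bridges C5 and C1 of the pericyclic array, the oxygen leaving the ring and C2, C3 and C4 entering it. No sp3 stereocentre is created; the one new stereo-element, the C4=C5 geometry, is controlled by the oxocane, whose gauche endocyclic C1–O–C5–C6 torsion forces C6 into the pseudo-axial site (reinforced by the C4 methyl, which disfavours an equatorial C6), so that C3 and C6 end up cis (Z). The step needs periselectivity over the Cope shift of the C3=C4–C5–C6–C7=C11 1,5-diene and over acid-induced migration of the enol ether double bond, and the lower barrier of the single 2-alkyl allyl vinyl ether unit together with neutral base-washed conditions secures it. C6, C8 and C10 are spectators and the sacrificial C5 carbinol centre is erased, so its configuration does not matter for the product.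

Step 13
Reactants: 17 cyclodecenone MOM ether
Product: 18 (2S,4R,6S,7Z)-4-(tert-butyldimethylsilyloxy)-6-hydroxy-2,8-dimethyl-5-methylidenecyclodec-7-en-1-one
Conditions: Me2BBr, CH2Cl2, −78 °C; then THF/sat. aq NaHCO3
Reagents that add atoms: none
Why: Bromoborane acetal cleavage attacks the outer MOM oxygen at low temperature, so the doubly allylic C6–O bond is never ionised, and the silyl ether, ketone and both alkenes survive.

Step 14
Reactants: 18 (Z)-allylic alcohol
Product: 19 (4S,5R,6R,8R,10S)-8-(tert-butyldimethylsilyloxy)-4,5-epoxy-6-hydroxy-4,10-dimethyl-7-methylidenecyclodecan-1-one (cis-epoxide, O syn to O6)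
Conditions: VO(acac)2 (cat.), t-BuOOH (1 equiv), CH2Cl2, 0 °C
Reagents that add atoms: tert-butyl hydroperoxide, CC(C)(C)OO
Why: In this hydroxyl-directed vanadium-catalysed epoxidation the C6 vanadate delivers oxygen through a small O–C6–C5=C4 dihedral, the mode that gives cis-epoxy alcohols from medium-ring (Z)-allylic alcohols, which sets 4S,5R; the trisubstituted C4=C5 bond is more nucleophilic than the C7 methylene, which is deactivated by two allylic C–O bonds.

Step 15
Reactants: 19 epoxy alcohol
Product: 20 (4S,5R,6S,8R,10S)-8-(tert-butyldimethylsilyloxy)-4,5-epoxy-6-hydroxy-4,10-dimethylcyclodecane-1,7-dione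
Conditions: O3, CH2Cl2, −78 °C; Me2S
Reagents that add atoms: ozone, [O-][O+]=O
Why: Ozonolysis of the only remaining C=C unmasks the C7 ketone under neutral reductive work-up that spares the epoxide and the α-stereocentres.

Step 16
Reactants: 21 trimethyl 2-phosphonoacrylate; 22 4-methoxybenzyl alcohol
Product: 23 methyl 2-(dimethoxyphosphoryl)-3-[(4-methoxybenzyl)oxy]propanoate (racemic)
Conditions: t-BuOK (cat.), THF, 0 °C to rt
Reagents that add atoms: none
Why: Base-catalysed oxa-Michael addition to the doubly activated alkene installs the protected C13 oxygen; the acidic centre (future C11) becomes sp2 later.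

Step 17
Reactants: 23 phosphono ester
Product: 24 2-(dimethoxyphosphoryl)-3-[(4-methoxybenzyl)oxy]propanoic acid
Conditions: LiOH (1 equiv), THF/H2O, 0 °C; aq HCl to pH 3
Reagents that add atoms: lithium hydroxide, [Li+].[OH-]
Why: In this saponification the carboxylic methyl ester is hydrolysed faster than the phosphonate methyl esters at 0 °C.

Step 18
Reactants: 20 α-hydroxy ketone; 24 phosphono acid
Product: 25 C6 ester of 20 with 24 (4S,5R,6S,8R,10S; C11 epimers)
Conditions: DCC, DMAP (cat.), CH2Cl2, 0 °C to rt
Reagents that add atoms: none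
Why: Steglich esterification acylates the only free hydroxyl (O6), placing C11–C13 next to the C7 ketone without strong base.

Step 19
Reactants: 25 keto phosphonate
Product: 26 (4S,5R,6R,8R,10S)-8-(tert-butyldimethylsilyloxy)-4,5-epoxy-13-(4-methoxybenzyloxy)-1-oxogermacr-7(11)-en-12,6-olide
Conditions: LiCl, i-Pr2NEt, MeCN, 0 °C to rt
Reagents that add atoms: none
Why: Intramolecular Horner–Wadsworth–Emmons olefination (Masamune–Roush conditions) closes the five-membered ring onto C7 and not the remote C1 ketone; the ring fixes the alkene geometry, both C11 epimers converge, and the weak base spares C6-H, C10-H and the epoxide.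

Step 20
Reactants: 26 silyl ether
Product: 27 the corresponding C8 alcohol
Conditions: TBAF, AcOH (1:1), THF, 0 °C to rt
Reagents that add atoms: none
Why: Acetic-acid-buffered fluoride desilylation is close to neutral, which avoids γ-deprotonation of the butenolide as well as acid opening of the epoxide.

Step 21
Reactants: 27 C8 alcohol
Product: 28 C8 methacrylate with C13 still PMB-protected
Conditions: methacrylic anhydride, Et3N, DMAP (cat.), CH2Cl2, 0 °C
Reagents that add atoms: methacrylic anhydride, C=C(C)C(=O)OC(=O)C(C)=C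
Why: DMAP-catalysed acylation of the only free hydroxyl proceeds with retention at C8.

Step 22
Reactants: 28 PMB ether
Product: 29 13-hydroxy compound
Conditions: DDQ, CH2Cl2/pH 7 buffer, 0 °C
Reagents that add atoms: none
Why: Oxidative PMB cleavage by hydride abstraction from the electron-rich benzyl ether leaves the electron-poor alkenes, epoxide, ketone and esters untouched.

Step 23
Reactants: 29 primary allylic alcohol
Product: 30 target CNP0128625.1, (4S,5R,6R,8R,10S)-13-acetoxy-4,5-epoxy-8-methacryloyloxy-1-oxogermacr-7(11)-en-12,6-olide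
Conditions: Ac2O, pyridine, CH2Cl2, 0 °C
Reagents that add atoms: acetic anhydride, CC(=O)OC(C)=O
Why: Mild acetylation of the primary alcohol as the last step keeps the sensitive 2-(acetoxymethyl)butenolide away from fluoride and stronger bases.

Compound list
1 | 2-methylidenepropane-1,3-diol | C=C(CO)CO | starting material
2 | 2-[(methoxymethoxy)methyl]prop-2-en-1-ol | C=C(CO)COCOC | intermediate
3 | 2-[(methoxymethoxy)methyl]prop-2-enal | C=C(C=O)COCOC | intermediate
4 | (R)-3-bromo-2-methylpropan-1-ol | BrC[C@H](C)CO | starting material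
5 | (R)-(3-bromo-2-methylpropoxy)(tert-butyl)dimethylsilane | BrC[C@H](C)CO[Si](C)(C)C(C)(C)C | intermediate
6 | (R)-tert-butyl(3-iodo-2-methylpropoxy)dimethylsilane | IC[C@H](C)CO[Si](C)(C)C(C)(C)C | intermediate
7 | bis[(R)-3-(tert-butyldimethylsilyloxy)-2-methylpropyl]zinc | CC(C)(C)[Si](C)(C)OC[C@@H](C)C[Zn]C[C@H](C)CO[Si](C)(C)C(C)(C)C | intermediate
8 | (3R,5S)-6-(tert-butyldimethylsilyloxy)-2-[(methoxymethoxy)methyl]-5-methylhex-1-en-3-ol | COCOCC(=C)[C@H](O)C[C@H](C)CO[Si](C)(C)C(C)(C)C | intermediate
9 | (8R,10S)-bis-TBS allyl MOM ether | COCOCC(=C)[C@H](O[Si](C)(C)C(C)(C)C)C[C@H](C)CO[Si](C)(C)C(C)(C)C | intermediate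
10 | methacrolein | C=C(C)C=O | starting material
11 | γ-(methoxymethoxy)allyl-diisopinocampheylborane (B on C11, OMOM cis to CH2B) | COCO/C=C(\CB([C@@H]1C[C@@H]2C[C@H]([C@H]1C)C2(C)C)[C@@H]1C[C@@H]2C[C@H]([C@H]1C)C2(C)C)[C@H](O[Si](C)(C)C(C)(C)C)C[C@H](C)CO[Si](C)(C)C(C)(C)C | intermediate
12 | (5R,6R,8R,10S)-syn-homoallylic alcohol | C=C(C)[C@@H](O)[C@H](OCOC)C(=C)[C@H](O[Si](C)(C)C(C)(C)C)C[C@H](C)CO[Si](C)(C)C(C)(C)C | intermediate
13 | (5R,6R,8R,10S)-C1,C5-diol | C=C(C)[C@@H](O)[C@H](OCOC)C(=C)[C@H](O[Si](C)(C)C(C)(C)C)C[C@H](C)CO | intermediate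
14 | (5R,6R,8R,10S)-seco acid | C=C(C)[C@@H](O)[C@H](OCOC)C(=C)[C@H](O[Si](C)(C)C(C)(C)C)C[C@H](C)C(=O)O | intermediate
15 | (5R,6R,8R,10S)-eight-membered lactone (oxocan-2-one) | C=C(C)[C@H]1OC(=O)[C@@H](C)C[C@@H](O[Si](C)(C)C(C)(C)C)C(=C)[C@H]1OCOC | intermediate
16 | (5R,6R,8R,10S)-2-methyleneoxocane | C=C(C)[C@H]1OC(=C)[C@@H](C)C[C@@H](O[Si](C)(C)C(C)(C)C)C(=C)[C@H]1OCOC | intermediate
17 | (4Z,6S,8R,10S)-cyclodecenone MOM ether | CC(C)(C)[Si](C)(C)O[C@@H]1C[C@H](C)C(=O)CC/C(C)=C\[C@H](OCOC)C1=C | intermediate
18 | (4Z,6S,8R,10S)-6-hydroxycyclodecenone | CC(C)(C)[Si](C)(C)O[C@@H]1C[C@H](C)C(=O)CC/C(C)=C\[C@H](O)C1=C | intermediate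
19 | (4S,5R,6R,8R,10S)-epoxy alcohol | CC(C)(C)[Si](C)(C)O[C@@H]1C[C@H](C)C(=O)CC[C@]2(C)O[C@@H]2[C@H](O)C1=C | intermediate
20 | (4S,5R,6S,8R,10S)-6-hydroxy-1,7-dione | CC(C)(C)[Si](C)(C)O[C@@H]1C[C@H](C)C(=O)CC[C@]2(C)O[C@@H]2[C@H](O)C1=O | intermediate
21 | trimethyl 2-phosphonoacrylate | COC(=O)C(=C)P(=O)(OC)OC | starting material
22 | 4-methoxybenzyl alcohol | COc1ccc(CO)cc1 | starting material
23 | methyl 2-(dimethoxyphosphoryl)-3-[(4-methoxybenzyl)oxy]propanoate | COC(=O)C(COCc1ccc(OC)cc1)P(=O)(OC)OC | intermediate
24 | 2-(dimethoxyphosphoryl)-3-[(4-methoxybenzyl)oxy]propanoic acid | OC(=O)C(COCc1ccc(OC)cc1)P(=O)(OC)OC | intermediate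
25 | C6 phosphono ester of 20 | CC(C)(C)[Si](C)(C)O[C@@H]1C[C@H](C)C(=O)CC[C@]2(C)O[C@@H]2[C@H](OC(=O)C(COCc2ccc(OC)cc2)P(=O)(OC)OC)C1=O | intermediate
26 | 8-O-TBS, 13-O-PMB butenolide | CC(C)(C)[Si](C)(C)O[C@@H]1C[C@H](C)C(=O)CC[C@]2(C)O[C@@H]2[C@@H]2OC(=O)C(COCc3ccc(OC)cc3)=C21 | intermediate
27 | 8-hydroxy, 13-O-PMB butenolide | O[C@@H]1C[C@H](C)C(=O)CC[C@]2(C)O[C@@H]2[C@@H]2OC(=O)C(COCc3ccc(OC)cc3)=C21 | intermediate
28 | 8-methacrylate, 13-O-PMB butenolide | C=C(C)C(=O)O[C@@H]1C[C@H](C)C(=O)CC[C@]2(C)O[C@@H]2[C@@H]2OC(=O)C(COCc3ccc(OC)cc3)=C21 | intermediate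
29 | 8-methacrylate, 13-hydroxy butenolide | C=C(C)C(=O)O[C@@H]1C[C@H](C)C(=O)CC[C@]2(C)O[C@@H]2[C@@H]2OC(=O)C(CO)=C21 | intermediate
30 | CNP0128625.1 | C=C(C)C(=O)O[C@@H]1C[C@H](C)C(=O)CC[C@]2(C)O[C@@H]2[C@@H]2OC(=O)C(COC(C)=O)=C21 | target

Total step count: 23. Longest linear sequence: 19 steps (4 to 30 through steps 3–15 and 18–23).

Steps most likely to fail

1. Step 12. The [3,3] shift may need a temperature at which the Cope rearrangement of the C3=C4–C5–C6–C7=C11 diene, migration of the enol ether double bond towards C10, or loss of Z-selectivity compete.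
   - Fallback: it sets out from 16. Triisobutylaluminium in CH2Cl2 (−78 °C to rt) would drive the same O–C5/C2–C3 reorganisation as a Lewis-acid-accelerated Claisen shift far below the Cope threshold.
   - The aluminium-bound ketone is reduced in situ by β-hydride transfer to the (Z)-cyclodecenol F1 (C1 epimers). Dess–Martin oxidation of the cyclodecenol F1 returns to 17.

2. Step 10. Oligomerisation may outrun eight-membered ring closure, and acyl transfer to the hindered C5 carbinol may be slow.
   - Fallback: it sets out from 14 and activates the alcohol instead of the acid. Mitsunobu macrolactonisation (PPh3, DIAD, toluene, high dilution) forms the O–C5 bond with inversion and gives the C5-epimeric lactone F2.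
   - Petasis methylenation as in step 11 gives the C5-epimeric enol ether F3. Its [3,3] shift erases C5, so the sequence comes back to the route at 17.

3. Step 7. Lithiation of the hindered 2-substituted allyl ether may be incomplete. Silyl migration from O8 to the allyl anion may occur. Facial selectivity may be eroded by a mismatch between the C8 centre and the isopinocampheyl groups.
   - Fallback: it sets out from 9. Ozonolysis of the C7 methylene gives the α-alkoxy ketone F4.
   - Enolisation towards C6 with dicyclohexylboron chloride/Et3N and aldol addition to methacrolein should give the syn-aldol F5 under control of the C8 silyloxy stereocentre.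
   - Non-basic Petasis methylenation of the C7 ketone of F5 comes back to the route at 12.

Further compounds
F1 | step 12 | (4Z,6S,8R,10S)-8-(tert-butyldimethylsilyloxy)-6-(methoxymethoxy)-4,10-dimethyl-7-methylidenecyclodec-4-en-1-ol (C1 epimers) | CC(C)(C)[Si](C)(C)O[C@@H]1C[C@H](C)C(O)CC/C(C)=C\[C@H](OCOC)C1=C
F2 | step 10 | (5S,6R,8R,10S)-lactone, C5 epimer of 15 | C=C(C)[C@@H]1OC(=O)[C@@H](C)C[C@@H](O[Si](C)(C)C(C)(C)C)C(=C)[C@H]1OCOC
F3 | step 10 | (5S,6R,8R,10S)-2-methyleneoxocane, C5 epimer of 16 | C=C(C)[C@@H]1OC(=C)[C@@H](C)C[C@@H](O[Si](C)(C)C(C)(C)C)C(=C)[C@H]1OCOC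
F4 | step 7 | (8R,10S)-1-(methoxymethoxy)-3,6-bis(tert-butyldimethylsilyloxy)-5-methylhexan-2-one | COCOCC(=O)[C@H](O[Si](C)(C)C(C)(C)C)C[C@H](C)CO[Si](C)(C)C(C)(C)C
F5 | step 7 | (5R,6S,8R,10S)-syn-aldol (C7 ketone analogue of 12) | C=C(C)[C@@H](O)[C@H](OCOC)C(=O)[C@H](O[Si](C)(C)C(C)(C)C)C[C@H](C)CO[Si](C)(C)C(C)(C)C
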